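The easy step comes first: in the blue run the starting material stands at 52.4% after 6.00 min, and that reading gives a half-life of 6.44 min, the length of one turnover, so that the turnover count n of a flask is its time divided by this half-life, and the fraction of starting material left is 0.5 raised to the power n.

| flask | starting material | capture agent | remark | time |
|---|---|---|---|---|
| blue | 0.30 M | 0.13 M | run made earlier |  |
| violet | 0.30 M | 0.20 M | run made earlier |  |
| grey | 0.45 M | 0.090 M | run made earlier |  |
| beta | 0.30 M | 0.0900 M |  | 8.0 min |
| theta | 0.30 M | 0.0900 M |  | 12 min |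

| run | time / min | starting material / % | target / % | intermediate A / % | intermediate B / % | intermediate C / % |
|---|---|---|---|---|---|---|
| blue | 1.00 | 89.4 | 0.3 | 5.5 | 4.5 | 0.1 |
| blue | 2.00 | 80.5 | 0.6 | 5.7 | 11.7 | 1.5 |
| blue | 3.00 | 72.7 | 1.5 | 5.3 | 18.1 | 3.8 |
| blue | 4.00 | 65.0 | 1.9 | 4.6 | 23.0 | 5.7 |
| blue | 5.00 | 58.1 | 2.1 | 4.0 | 26.9 | 8.2 |
| blue | 6.00 | 52.4 | 1.8 | 4.0 | 30.6 | 10.9 |
| violet | 0.500 | 95.1 | 0.3 | 4.1 | 1.8 | 0 |
| violet | 0.833 | 91.9 | 0.3 | 4.3 | 3.6 | 0.2 |
| violet | 1.33 | 86.5 | 0.9 | 4.9 | 6.9 | 0.5 |
| violet | 2.50 | 75.9 | 1.0 | 5.5 | 15.3 | 1.8 |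
| violet | 4.00 | 65.1 | 1.1 | 4.4 | 23.2 | 5.7 |
| violet | 6.00 | 52.3 | 1.6 | 3.8 | 29.7 | 11.0 |
| grey | 0.500 | 94.9 | 0.3 | 3.1 | 1.5 | 0 |
| grey | 1.50 | 85.1 | 0.6 | 5.6 | 8.3 | 1.1 |
| grey | 3.00 | 72.4 | 1.5 | 4.8 | 17.8 | 3.6 |
| grey | 5.00 | 58.4 | 2.5 | 4.0 | 27.1 | 7.9 |
| grey | 6.00 | 52.4 | 2.5 | 3.9 | 30.5 | 11.0 |

(standard deviation of a reading: 0.3 percentage points)



- which of these there is most of at the end, counted by the starting material in it, beta (starting material / intermediate A / intermediate C / intermediate B)
- which of these there is most of at the end, counted by the starting material in it, theta (starting material / intermediate A / intermediate C / intermediate B)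
- final amount of the leader among these, as a percentage of the starting material charged, in beta
- final amount of the leader among these, as a percentage of the starting material charged, in theta

The grey run looks nearly the same as beta, with the same 0.090 M of capture agent but 0.45 M of starting material instead of 0.30 M, yet after 6.00 min it holds 52.4% of starting material, as the blue run does with 0.13 M of capture agent, while the violet run holds 52.3% with 0.20 M. So, within these runs, the decay is first-order and the percentage follows the time, which puts beta at a count of 1.24 and theta at 1.86.

In the blue run at 6.00 min, intermediate B (B) holds 64.3% of what has left the starting material, and if that share carries over, B draws level with the starting material at a critical count of 1.35, which is 8.71 min. Beta stops below this count, so the reckoning here leaves starting material ahead in beta, at 42.2% against 37.1% of B. Theta stops beyond it, so the reckoning here puts B ahead in theta, with 27.5% of starting material against 46.6% of B.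

The forecast names starting material in beta at 42.2% and intermediate B in theta at 35%, the same leaders, but its figure for theta lies 12 percentage points below the reckoning here, on the ground that “B plateaus, so it leads by then”.

The flasks give starting material in beta at 42.1% and intermediate B in theta at 43.1%, which is 8.1 points above the forecast and 3.5 points below the reckoning here.

    capture agent + intermediate A → trapped intermediate (k = 0.00250 L mol⁻¹ s⁻¹)
    starting material → intermediate A (k = 0.00180 s⁻¹)
    intermediate A → intermediate B (k = 0.0260 s⁻¹)
    intermediate B ⇌ intermediate C (K = 0.840, k = 0.00260 s⁻¹)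
    intermediate A ⇌ target (K = 0.490, k = 0.00270 s⁻¹)

Theta's count reckoned 27.5% of starting material left, and theta holds 27.4%. The neighbouring flask, theta read at 50 min, stands at a count of 7.77, past the critical count, which reckons 0.458% of starting material left. That neighbouring flask holds 0.45% of starting material, with 53.7% in B and 44.9% in intermediate C.

(The readings are simulated with made-up constants.)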